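The earlier runs and the new flask stem from a simulated flask for an exercise, and the scatter is random.

More product stands in the gamma run, which is the very flask asked about followed so far, than spent carrier was charged: 15.8% of the substrate, or 3.31 mM, against 0.61 mM. So we keep the books of this flask by its turnover budget, the product made per unit of spent carrier charged, which reads 5.43.

| setting | gamma | epsilon | flask |
|---|---|---|---|
| substrate | 0.021 M | 0.021 M | 0.021 M |
| salt in the second phase | 0.0231 M | 0.012 M | 0.0231 M |
| capture agent | 2.1 mM | 2.1 mM | 2.10 mM |
| spent carrier | 0.61 mM | 0.61 mM | 0.61 mM |
| remark | the very flask that is asked about, followed so far | run made earlier |  |
| time |  |  | 6.0 h |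
| volume of the second phase over the first |  |  | 1.0 |

- gamma (time / min: product / %, substrate / %): 40.0: 15.6, 84.6; 90.0: 15.5, 84.0; 180: 16.3, 83.7; 300: 15.7, 84.0
- epsilon (time / min: product / %, substrate / %): 20.0: 7.1, 93.2; 40.0: 7.9, 92.3; 60.0: 8.5, 91.0; 80.0: 8.9, 91.9

(readings scatter by 0.3 percentage points)

- charges count per volume of the first phase; a concentration in a rate is the amount of a species over the volume of its own phase; every rate counts per litre of the first phase
- what is taken out of product is counted as made
- the earlier runs were read with a standard deviation of 0.3 percentage points
- the earlier runs hold the two phases in the same ratio of volumes as the flask asked about
- additions bring no volume worth counting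

- amber: change nothing and wait 2.0 h more
- red: at 6.0 h add substrate, 50.0% of the amount charged, then wait 2.0 h
- ochre: at 6.0 h take out 90% of the product then present, then wait 2.0 h

- product, in percent of the substrate first charged, at 6.0 h
- the remedy with the largest gain of product, or "none" below 2 percentage points (amber / red / ochre / none)
- product present, with what was taken out counted in, in percent of the substrate first charged, after red
- product present, with what was taken out counted in, in percent of the substrate first charged, after ochre

Our ledger, entry by entry:

- Substrate: at 300 min the gamma run reads 15.7% of product and 84.0% of substrate, together 99.7%, so the substrate books close within the scatter, and with that much substrate still standing it is not the limiting reagent.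
- Salt in the second phase: the 0.0231 M charged is 6.98 times the product made, so even at one salt per product this entry stays far from empty.
- Time: product moved by 0.1 percentage points between 40.0 min and 300 min, less than the scatter of 0.3 points, so with both reagents present we book the carrier as the limiting reagent, its turns having been used by the first reading, while the capture agent, at 3.44 times the carrier, is enough to take it out of work.
- Epsilon: its last reading gives a budget of 3.06, and the gamma budget stands 1.77 times above it for 1.92 times the salt, so we read the budget as a contest: at each turn spent carrier meets salt, which returns it to work, or capture agent, which ends it.
- Closing the books: in our books this flask has used its budget by the first reading, so we enter nothing further for added substrate or for product taken out, and we reckon 15.8% now, the same after red and after ochre, and no remedy worth its time.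

The forecast gave 15.8% (15.4% to 16.2%), 15.9% after red (15.4% to 18.5%), 15.9% after ochre (15.4% to 18%) and none as the remedy, judging that “The stall therefore looks like lost activity”; its figures for the remedies stand slightly above our 15.8%, and the choice is the same.

The flask gives 16.1% at 6.0 h, 16.1% after red and 16.1% after ochre, so the choice is none.

    spent carrier + salt in the second phase ⇌ fresh carrier + spent salt in the second phase (K = 0.800, k = 0.440 M⁻¹ s⁻¹)
    substrate + fresh carrier → product + spent carrier (k = 3.50 M⁻¹ s⁻¹)
    spent carrier + capture agent → trapped intermediate (k = 0.940 M⁻¹ s⁻¹)

At 7.71 min spent carrier was used by salt in the second phase 5.6 times as fast as by capture agent (forward rate of the reversible step alone), and the flask's product comes to 5.54 per carrier charged, beside the budget of 5.43 read from the gamma run. Carried to the neighbour flask with 0.0084 M of substrate, other charges held, that budget gives 39.4%, and the neighbour flask made 39.2%.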